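**Assumption:** germacrane locants are used (C1=C10 alkene, C3 angelate, C4–C5 oxirane, C6 acetate, C7 isopropyl); the SMILES is read as (1(10)E,3S,4R,5R,6R,7S) with a (Z)-2-methylbut-2-enoate.

## Retrosynthetic overview

1. The ten-membered ring is closed last, at C9–C10, by nickel-catalysed electroreductive coupling of the alkenyl iodide and the primary alkyl iodide of 22 (the oxirane is made first, the carbocycle second).
2. C6–C7 and both of their stereocentres come from an anti-selective, Felkin-controlled addition of a γ-isopropylallylchromium to epoxy aldehyde 15; its vinyl group becomes C8–C9.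
3. The C3/C4/C5 triad comes from hydroxyl-directed epoxidation of (E)-allylic alcohol 11, then Mitsunobu inversion at C3, which also installs the angelate.
4. The chain of 11 comes from a Horner–Wadsworth–Emmons olefination (C4=C5), a hydrozirconation–iodination (C10–I) and propynyl opening of methyl (R)-glycidate 1 (C1–C2), the only source of chirality.

## Route

Step 1
Reactants: 1 methyl (2R)-oxirane-2-carboxylate (methyl (R)-glycidate); 2 prop-1-yn-1-yllithium
Product: 3 methyl (2R)-2-hydroxyhex-4-ynoate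
Conditions: 2 and BF3·OEt2, THF, −78 °C; then 1, −78 °C; aq. NH4Cl
Reagents that add atoms: none
Why: Yamaguchi-type BF3-promoted alkynylation is an SN2 opening at the unsubstituted oxirane CH2 only, so the purchased stereocentre (future C3, R) is carried over unchanged and the ester is not attacked at −78 °C.

Step 2
Reactants: 3 methyl (2R)-2-hydroxyhex-4-ynoate
Product: 4 methyl (2R)-2-(triethylsilyloxy)hex-4-ynoate
Conditions: Et3SiCl, imidazole, CH2Cl2, 0 °C
Reagents that add atoms: chlorotriethylsilane, CC[Si](Cl)(CC)CC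
Why: Silyl ether formation (retention) masks the hydroxyl so that the later olefination cannot lactonise to a butenolide and the α-oxygenated ketone is not handled as an alkoxide.

Step 3
Reactants: 4 methyl (2R)-2-(triethylsilyloxy)hex-4-ynoate
Product: 6 (3R)-3-(triethylsilyloxy)hept-5-yn-2-one, via silyl ketone 5 (not isolated)
Conditions: Me3SiCH2Li (2.2 equiv), pentane–THF, −78 → 0 °C; then MeOH, aq. NH4Cl
Reagents that add atoms: (trimethylsilyl)methyllithium, C[Si](C)(C)C[Li]
Why: Acyl substitution by the silylmethyl anion stops at the ketone because α-silyl ketone 5 is at once deprotonated on its silyl-bearing carbon (which also keeps C3–H from enolising) and loses silicon on the methanolic quench (ester to methyl ketone conversion).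

Step 4
Reactants: 6 (3R)-3-(triethylsilyloxy)hept-5-yn-2-one
Product: 7 ethyl (2E,4R)-3-methyl-4-(triethylsilyloxy)oct-2-en-6-ynoate
Conditions: (EtO)2P(O)CH2CO2Et, NaH, THF, 0 °C → rt
Reagents that add atoms: triethyl phosphonoacetate, CCOC(=O)CP(=O)(OCC)OCC
Why: Horner–Wadsworth–Emmons olefination of the α-branched methyl ketone places the ester trans to the bulky silyloxy-bearing branch, giving the (E)-trisubstituted C4=C5 alkene without touching C3.

Step 5
Reactants: 7 ethyl (2E,4R)-3-methyl-4-(triethylsilyloxy)oct-2-en-6-ynoate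
Product: 9 (2E,4R)-3-methyloct-2-en-6-yne-1,4-diol, via silyl ether 8 (not isolated)
Conditions: i-Bu2AlH, CH2Cl2, −78 °C; then 1 M HCl, THF, 0 °C → rt
Reagents that add atoms: none
Why: DIBAL-H 1,2-reduction of the enoate gives the allylic alcohol and the dilute-acid work-up cleaves the labile triethylsilyl ether, leaving alkyne, alkene geometry and stereocentre intact.

Step 6
Reactants: 9 (2E,4R)-3-methyloct-2-en-6-yne-1,4-diol
Product: 11 (2E,4R,6E)-7-iodo-3-methylocta-2,6-diene-1,4-diol, via alkenylzirconocene 10 (not isolated)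
Conditions: Cp2Zr(H)Cl (4.5 equiv), THF, 45 °C; then I2, 0 °C
Reagents that add atoms: iodine, II
Why: Hydrozirconation is a syn addition that, with excess reagent, settles zirconium on the less hindered methyl-bearing alkyne carbon, and iodinolysis with retention gives the (E)-2-iodoalkene with iodine trans to the chain; the trisubstituted alkene is inert.

Step 7
Reactants: 11 (2E,4R,6E)-7-iodo-3-methylocta-2,6-diene-1,4-diol
Product: 12 (1R,3E)-1-[(2R,3R)-3-(hydroxymethyl)-2-methyloxiran-2-yl]-4-iodopent-3-en-1-ol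
Conditions: VO(acac)2 (5 mol%), t-BuOOH, CH2Cl2, 0 °C
Reagents that add atoms: tert-butyl hydroperoxide, CC(C)(C)OO
Why: Vanadium-catalysed hydroxyl-directed epoxidation: with a methyl geminal to the carbinol (A(1,2) strain) the C3–H eclipses that methyl and oxygen is delivered to the alkene face on the hydroxyl side, giving the erythro (3R,4R,5R) trans-epoxide from the (E)-alkene while the electron-poor iodoalkene is left alone.

Step 8
Reactants: 12 (1R,3E)-1-[(2R,3R)-3-(hydroxymethyl)-2-methyloxiran-2-yl]-4-iodopent-3-en-1-ol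
Product: 13 (2S,3R)-3-[(1R,3E)-1-hydroxy-4-iodopent-3-en-1-yl]-3-methyloxirane-2-carbaldehyde
Conditions: TEMPO (10 mol%), PhI(OAc)2, CH2Cl2, rt
Reagents that add atoms: none
Why: Oxoammonium (TEMPO) oxidation is selective for the primary alcohol, so the secondary C3–OH, the oxirane and the iodoalkene survive and no stereocentre is touched.

Step 9
Reactants: 13 (2S,3R)-3-[(1R,3E)-1-hydroxy-4-iodopent-3-en-1-yl]-3-methyloxirane-2-carbaldehyde; 14 (2Z)-2-methylbut-2-enoic acid (angelic acid)
Product: 15 (1S,3E)-1-[(2R,3S)-3-formyl-2-methyloxiran-2-yl]-4-iodopent-3-en-1-yl (2Z)-2-methylbut-2-enoate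
Conditions: PPh3, DIAD (betaine pre-formed), toluene, 0 °C → rt
Reagents that add atoms: none
Why: Mitsunobu esterification is an SN2 displacement of the oxyphosphonium by angelate, which inverts C3 to S (threo to the oxirane) and brings the (Z)-ester in as a nucleophile, avoiding the acyl activation that isomerises angelates to tiglates.

Step 10
Reactants: 16 4-methylpent-1-en-3-ol (racemic)
Product: 17 (2E)-1-bromo-4-methylpent-2-ene
Conditions: PBr3, Et2O, 0 °C
Reagents that add atoms: phosphorus tribromide, BrP(Br)Br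
Why: Bromination with allylic transposition (SN2′) gives mainly the primary (E)-bromide, and any secondary isomer converges to the same allylchromium in step 11.

Step 11
Reactants: 15 (1S,3E)-1-[(2R,3S)-3-formyl-2-methyloxiran-2-yl]-4-iodopent-3-en-1-yl (2Z)-2-methylbut-2-enoate; 17 (2E)-1-bromo-4-methylpent-2-ene
Product: 19 (1S,3E)-1-{(2R,3R)-3-[(1R,2R)-1-hydroxy-2-(propan-2-yl)but-3-en-1-yl]-2-methyloxiran-2-yl}-4-iodopent-3-en-1-yl (2Z)-2-methylbut-2-enoate, via allylchromium dichloride 18 (not isolated)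
Conditions: CrCl2 (nickel-free, 4 equiv), 17 (2 equiv), THF, 0 °C; aq. NH4Cl
Reagents that add atoms: none
Why: Nozaki–Hiyama allylation: γ-substituted allylchromium 18 adds through a chair transition state with isopropyl equatorial (C6-OH/C7-iPr anti) and attacks anti to the oxirane C5–O bond on the face away from quaternary C4 (Felkin–Anh/Cornforth, erythro C5/C6), setting C6 and C7 as in the target, while nickel-free CrCl2 leaves alkenyl iodide, ester and oxirane alone.

Step 12
Reactants: 19 (homoallylic alcohol from step 11)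
Product: 20 (1S,3E)-1-{(2R,3R)-3-[(1R,2R)-1-(acetyloxy)-2-(propan-2-yl)but-3-en-1-yl]-2-methyloxiran-2-yl}-4-iodopent-3-en-1-yl (2Z)-2-methylbut-2-enoate
Conditions: Ac2O, pyridine, DMAP (cat.), CH2Cl2, 0 °C
Reagents that add atoms: acetic anhydride, CC(=O)OC(C)=O
Why: DMAP-catalysed acylation of the secondary alcohol with retention under buffered conditions that do not open or migrate the oxirane.

Step 13
Reactants: 20 (acetate from step 12)
Product: 22 (1S,3E)-1-{(2R,3R)-3-[(1R,2S)-1-(acetyloxy)-4-iodo-2-(propan-2-yl)butyl]-2-methyloxiran-2-yl}-4-iodopent-3-en-1-yl (2Z)-2-methylbut-2-enoate, via alkylborane 21 (not isolated)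
Conditions: 9-BBN-H, THF, 0 °C → rt; then NaOAc, ICl, MeOH, 0 °C
Reagents that add atoms: iodine monochloride, ClI
Why: 9-BBN hydroboration is anti-Markovnikov and touches only the monosubstituted alkene (not the iodoalkene or the enoate), and iododeboronation with ICl/NaOAc turns the primary C–B bond of 21 into the C9–I bond without a base strong enough to cleave the esters.

Step 14
Reactants: 22 (diiodide from step 13)
Product: 23 (1(10)E,3S,4R,5R,6R,7S)-6-acetoxy-4,5-epoxygermacr-1(10)-en-3-yl (2Z)-2-methylbut-2-enoate (target)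
Conditions: NiBr2(dme) (20 mol%), 4,4′-di-tert-butyl-2,2′-bipyridine (24 mol%), NaI (0.1 M), DMA, undivided cell, Zn anode, nickel-foam cathode, constant current 3 mA, 22 added by syringe pump over 12 h (final 2 mM), 20 °C
Reagents that add atoms: none
Why: Proposed new method: intramolecular nickel-catalysed electroreductive cross-electrophile coupling to a ten-membered (E)-cycloalkene — cathodically formed zerovalent nickel–bipyridine inserts into the alkenyl C10–I bond faster than into the primary alkyl iodide, one-electron reduction gives an alkenyl complex of monovalent nickel that abstracts iodine from the tethered C9–I of the same molecule, the C9 radical collapses on that metal to a trivalent alkenyl(alkyl)nickel metallacycle, and reductive elimination forms C9–C10 with retention of the E geometry (slow addition keeps the reaction intramolecular, the potential stays below direct reduction of esters and oxirane); the closest known reactions are the intermolecular nickel-catalysed electroreductive coupling of alkenyl halides with alkyl halides and nickel-catalysed reductive cyclisations to small rings, and no stereocentre is formed or touched.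

## Compound list

1 | methyl (2R)-oxirane-2-carboxylate | COC(=O)[C@H]1CO1 | starting material
2 | prop-1-yn-1-yllithium | [Li]C#CC | starting material
3 | methyl (2R)-2-hydroxyhex-4-ynoate | CC#CC[C@@H](O)C(=O)OC | intermediate
4 | methyl (2R)-2-(triethylsilyloxy)hex-4-ynoate | CC#CC[C@@H](O[Si](CC)(CC)CC)C(=O)OC | intermediate
5 | (3R)-3-(triethylsilyloxy)-1-(trimethylsilyl)hept-5-yn-2-one | CC#CC[C@@H](O[Si](CC)(CC)CC)C(=O)C[Si](C)(C)C | intermediate
6 | (3R)-3-(triethylsilyloxy)hept-5-yn-2-one | CC#CC[C@@H](O[Si](CC)(CC)CC)C(C)=O | intermediate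
7 | ethyl (2E,4R)-3-methyl-4-(triethylsilyloxy)oct-2-en-6-ynoate | CC#CC[C@@H](O[Si](CC)(CC)CC)/C(C)=C/C(=O)OCC | intermediate
8 | (2E,4R)-3-methyl-4-(triethylsilyloxy)oct-2-en-6-yn-1-ol | CC#CC[C@@H](O[Si](CC)(CC)CC)/C(C)=C/CO | intermediate
9 | (2E,4R)-3-methyloct-2-en-6-yne-1,4-diol | CC#CC[C@@H](O)/C(C)=C/CO | intermediate
10 | (2E,4R,6E)-3-methylocta-2,6-diene with Cp2Zr(Cl) on C7 and Cp2Zr(Cl)O on C1 and C4 | C/C(=C\C[C@@H](O[Zr](Cl)(C1C=CC=C1)C1C=CC=C1)/C(C)=C/CO[Zr](Cl)(C1C=CC=C1)C1C=CC=C1)[Zr](Cl)(C1C=CC=C1)C1C=CC=C1 | intermediate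
11 | (2E,4R,6E)-7-iodo-3-methylocta-2,6-diene-1,4-diol | C/C(I)=C\C[C@@H](O)/C(C)=C/CO | intermediate
12 | (1R,3E)-1-[(2R,3R)-3-(hydroxymethyl)-2-methyloxiran-2-yl]-4-iodopent-3-en-1-ol | C/C(I)=C\C[C@@H](O)[C@@]1(C)O[C@@H]1CO | intermediate
13 | (2S,3R)-3-[(1R,3E)-1-hydroxy-4-iodopent-3-en-1-yl]-3-methyloxirane-2-carbaldehyde | C/C(I)=C\C[C@@H](O)[C@@]1(C)O[C@@H]1C=O | intermediate
14 | (2Z)-2-methylbut-2-enoic acid (angelic acid) | C/C=C(/C)C(=O)O | starting material
15 | (1S,3E)-1-[(2R,3S)-3-formyl-2-methyloxiran-2-yl]-4-iodopent-3-en-1-yl (2Z)-2-methylbut-2-enoate | C/C=C(/C)C(=O)O[C@@H](C/C=C(\C)I)[C@@]1(C)O[C@@H]1C=O | intermediate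
16 | 4-methylpent-1-en-3-ol (racemic) | CC(C)C(O)C=C | starting material
17 | (2E)-1-bromo-4-methylpent-2-ene | CC(C)/C=C/CBr | intermediate
18 | [(2E)-4-methylpent-2-en-1-yl]chromium dichloride | CC(C)/C=C/C[Cr](Cl)Cl | intermediate
19 | (1S,3E)-1-{(2R,3R)-3-[(1R,2R)-1-hydroxy-2-(propan-2-yl)but-3-en-1-yl]-2-methyloxiran-2-yl}-4-iodopent-3-en-1-yl (2Z)-2-methylbut-2-enoate | C/C=C(/C)C(=O)O[C@@H](C/C=C(\C)I)[C@@]1(C)O[C@@H]1[C@H](O)[C@@H](C=C)C(C)C | intermediate
20 | (1S,3E)-1-{(2R,3R)-3-[(1R,2R)-1-(acetyloxy)-2-(propan-2-yl)but-3-en-1-yl]-2-methyloxiran-2-yl}-4-iodopent-3-en-1-yl (2Z)-2-methylbut-2-enoate | C/C=C(/C)C(=O)O[C@@H](C/C=C(\C)I)[C@@]1(C)O[C@@H]1[C@H](OC(C)=O)[C@@H](C=C)C(C)C | intermediate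
21 | (1S,3E)-1-{(2R,3R)-3-[(1R,2S)-1-(acetyloxy)-4-(9-borabicyclo[3.3.1]nonan-9-yl)-2-(propan-2-yl)butyl]-2-methyloxiran-2-yl}-4-iodopent-3-en-1-yl (2Z)-2-methylbut-2-enoate | C/C=C(/C)C(=O)O[C@@H](C/C=C(\C)I)[C@@]1(C)O[C@@H]1[C@H](OC(C)=O)[C@@H](CCB1C2CCCC1CCC2)C(C)C | intermediate
22 | (1S,3E)-1-{(2R,3R)-3-[(1R,2S)-1-(acetyloxy)-4-iodo-2-(propan-2-yl)butyl]-2-methyloxiran-2-yl}-4-iodopent-3-en-1-yl (2Z)-2-methylbut-2-enoate | C/C=C(/C)C(=O)O[C@@H](C/C=C(\C)I)[C@@]1(C)O[C@@H]1[C@H](OC(C)=O)[C@@H](CCI)C(C)C | intermediate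
23 | (1(10)E,3S,4R,5R,6R,7S)-6-acetoxy-4,5-epoxygermacr-1(10)-en-3-yl (2Z)-2-methylbut-2-enoate | C/C=C(/C)C(=O)O[C@H]1C/C=C(\C)CC[C@@H](C(C)C)[C@@H](OC(C)=O)[C@H]2O[C@]12C | target

## Step count and risks

Total steps: 14. Longest linear sequence: 13 (steps 1–9 and 11–14; step 10 is a one-step side branch).

**Step 14 (the new electroreductive ring closure).** The risks are oligomerisation, loss of iodine by reduction, and opening of the oxirane by zinc iodide. The fallback sets out from 20: hydroboration as in step 13 gives alkylborane 21, the iodination is left out, and 21 is closed by an intramolecular B-alkyl Suzuki–Miyaura coupling (PdCl2(dppf) 10 mol%, AsPh3, Cs2CO3, DMF–THF–H2O, 45 °C, 21 added over 10 h, 1 mM). This is a known thermal ring closure and comes back to the route at 23.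

**Step 9 (Mitsunobu at a carbinol next to a fully substituted oxirane carbon, with a weakly acidic acid).** The risks are no reaction, retention through oxirane participation, and side reactions of the aldehyde. The fallback sets out from 12 and separates inversion from acylation:
- the primary hydroxyl is silylated (t-BuMe2SiCl, imidazole, −20 °C) to silyl ether F1;
- Mitsunobu reaction with the stronger 4-nitrobenzoic acid (PPh3, DEAD, toluene) gives the inverted 4-nitrobenzoate F2;
- methanolysis (K2CO3, MeOH, 0 °C) gives the (1S)-alcohol F3;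
- Yamaguchi esterification with 14 (2,4,6-trichlorobenzoyl chloride, Et3N, then F3, toluene, 80 °C) gives the angelate F4;
- HF·pyridine in THF frees the primary alcohol F5;
- TEMPO/PhI(OAc)2 oxidation comes back to the route at 15.

**Step 11 (allylation that sets C6 and C7).** The risks are reduction of the epoxy aldehyde or insertion into the alkenyl iodide by CrCl2, and modest Felkin selectivity. The fallback sets out from 15 and 16 and replaces the Barbier generation of an organochromium by a pre-formed boron reagent. Compound 16 is borylated ([Pd(MeCN)4](BF4)2 cat., B2pin2, DMSO–MeOH, 50 °C) to pinacol (2E)-4-methylpent-2-enylboronate F6. F6 adds to 15 without any reducing metal (toluene, 20 °C, then aq. NaHCO3) through a closed boron-centred chair (E-reagent gives anti) and comes back to the route at 19.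

## Further compounds

F0 | step 14 | none | none
F1 | step 9 | (1R,3E)-1-[(2R,3R)-3-({[tert-butyl(dimethyl)silyl]oxy}methyl)-2-methyloxiran-2-yl]-4-iodopent-3-en-1-ol | C/C(I)=C\C[C@@H](O)[C@@]1(C)O[C@@H]1CO[Si](C)(C)C(C)(C)C
F2 | step 9 | (1S,3E)-1-[(2R,3R)-3-({[tert-butyl(dimethyl)silyl]oxy}methyl)-2-methyloxiran-2-yl]-4-iodopent-3-en-1-yl 4-nitrobenzoate | C/C(I)=C\C[C@H](OC(=O)c1ccc(cc1)[N+](=O)[O-])[C@@]1(C)O[C@@H]1CO[Si](C)(C)C(C)(C)C
F3 | step 9 | (1S,3E)-1-[(2R,3R)-3-({[tert-butyl(dimethyl)silyl]oxy}methyl)-2-methyloxiran-2-yl]-4-iodopent-3-en-1-ol | C/C(I)=C\C[C@H](O)[C@@]1(C)O[C@@H]1CO[Si](C)(C)C(C)(C)C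
F4 | step 9 | (1S,3E)-1-[(2R,3R)-3-({[tert-butyl(dimethyl)silyl]oxy}methyl)-2-methyloxiran-2-yl]-4-iodopent-3-en-1-yl (2Z)-2-methylbut-2-enoate | C/C=C(/C)C(=O)O[C@@H](C/C=C(\C)I)[C@@]1(C)O[C@@H]1CO[Si](C)(C)C(C)(C)C
F5 | step 9 | (1S,3E)-1-[(2R,3R)-3-(hydroxymethyl)-2-methyloxiran-2-yl]-4-iodopent-3-en-1-yl (2Z)-2-methylbut-2-enoate | C/C=C(/C)C(=O)O[C@@H](C/C=C(\C)I)[C@@]1(C)O[C@@H]1CO
F6 | step 11 | 4,4,5,5-tetramethyl-2-[(2E)-4-methylpent-2-en-1-yl]-1,3,2-dioxaborolane | CC(C)/C=C/CB1OC(C)(C)C(C)(C)O1
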